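**Retrosynthetic overview**

1. The target is 5,7,5'',7''-tetrahydroxy-4',4'''-dimethoxy-6,8''-biflavone (unit 1 = the 6-linked flavone, unit 2 = the 8-linked flavone). It is unmasked last by dealkylation, and both pyranone rings are cut together at O1–C2 and C4–C4a, giving a biaryl diphenol and two molecules of ethyl 3-(4-methoxyphenyl)propiolate.
2. The strategy rests on ring A of unit 2: a 1,3,5-trioxygenated benzene whose C8 carries the aryl group (C6 of unit 1) and sits between the oxygen-bearing C8a and C7, with the third oxygen at C5. A Danheiser benzannulation cuts it at C8–C8a, C6–C7 and C4a–C8a into 3-ethoxycyclobutenone (C8a, C4a, C5, C6) and an aryl siloxyalkyne (C8, C7), so the tetra-ortho-substituted biaryl bond is never made by coupling.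
3. The siloxyalkyne comes from 2-iodoresorcinol: isopropylation, iridium-catalysed borylation/oxidation to install the para oxygen (the later O1 of unit 1), benzylation, Sonogashira ethynylation, then acetylide oxidation and O-silylation.
4. Ring order: ring A of unit 1 is bought, ring A of unit 2 is built in step 7, both pyranone rings close in step 11, and the anisyl rings arrive with the propiolate.

Key step: step 7

Remark: the target SMILES defines no configuration at the C6–C8 biaryl axis, so the axis is not controlled and no stereocentre has to be set. The β-aryloxy enoates are drawn as the Z isomers expected from anti addition; an E isomer would converge in step 11.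

**Step 1**
Reactants: 1 2-iodobenzene-1,3-diol (2-iodoresorcinol)
Product: 2 2-iodo-1,3-di(propan-2-yloxy)benzene
Conditions: 2-bromopropane, K2CO3, DMF, 60 °C
Reagents that add atoms: 2-bromopropane, CC(C)Br
Why: Williamson etherification of both phenols; isopropyl ethers survive organolithium bases, heat, hydrogenolysis and acylation and should fall to BCl3 at the end without loss of the anisyl methyl ethers.

**Step 2**
Reactants: 2 2-iodo-1,3-di(propan-2-yloxy)benzene
Product: 4 4-iodo-3,5-di(propan-2-yloxy)phenol, via pinacol arylboronate 3 (not isolated)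
Conditions: B2pin2, [Ir(OMe)(cod)]2 (1.5 mol%), dtbpy (3 mol%), THF, 60 °C; then 30% H2O2, aq NaOH, 0 °C to rt
Reagents that add atoms: bis(pinacolato)diboron, CC1(C)OB(OC1(C)C)B1OC(C)(C)C(C)(C)O1 (boryl group of 3 only); hydrogen peroxide, OO
Why: Iridium-catalysed C–H borylation is sterically controlled and should take the only C–H without an ortho substituent (para to iodine), the flanked C–I bond is tolerated, and alkaline peroxide oxidises the C–B bond to the phenol at the same carbon.

**Step 3**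
Reactants: 4 4-iodo-3,5-di(propan-2-yloxy)phenol
Product: 5 5-(benzyloxy)-2-iodo-1,3-di(propan-2-yloxy)benzene
Conditions: BnBr, K2CO3, acetone, 50 °C
Reagents that add atoms: benzyl bromide, BrCc1ccccc1
Why: Williamson benzylation; the benzyl ether marks the oxygen that becomes O1 of unit 1 and is the only group later removed by hydrogenolysis.

**Step 4**
Reactants: 5 5-(benzyloxy)-2-iodo-1,3-di(propan-2-yloxy)benzene
Product: 6 {[4-(benzyloxy)-2,6-di(propan-2-yloxy)phenyl]ethynyl}(trimethyl)silane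
Conditions: ethynyltrimethylsilane, Pd(PPh3)2Cl2 (5 mol%), CuI (10 mol%), Et3N–THF, 60 °C
Reagents that add atoms: ethynyltrimethylsilane, C#C[Si](C)(C)C
Why: Sonogashira coupling; an aryl iodide keeps oxidative addition easy despite the two ortho alkoxy groups and the electron-rich ring.

**Step 5**
Reactants: 6 {[4-(benzyloxy)-2,6-di(propan-2-yloxy)phenyl]ethynyl}(trimethyl)silane
Product: 7 5-(benzyloxy)-2-ethynyl-1,3-di(propan-2-yloxy)benzene
Conditions: K2CO3 (0.2 equiv), MeOH–THF, rt
Reagents that add atoms: none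
Why: Base-catalysed methanolysis of the alkynyl C–Si bond (protodesilylation), to which all the ethers are inert.

**Step 6**
Reactants: 7 5-(benzyloxy)-2-ethynyl-1,3-di(propan-2-yloxy)benzene
Product: 10 ({[4-(benzyloxy)-2,6-di(propan-2-yloxy)phenyl]ethynyl}oxy)tri(propan-2-yl)silane, via lithium acetylide 8 (not isolated), via lithium ynolate 9 (not isolated)
Conditions: n-BuLi, THF, −78 °C; LiOOt-Bu (from t-BuOOH and LiN(SiMe3)2), −78 to 0 °C; then i-Pr3SiOTf, −78 °C
Reagents that add atoms: n-butyllithium, [Li]CCCC (lithium of 8 and 9 only); tert-butyl hydroperoxide, CC(C)(C)OO; triisopropylsilyl trifluoromethanesulfonate, CC(C)[Si](OS(=O)(=O)C(F)(F)F)(C(C)C)C(C)C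
Why: Known oxidation of a lithium acetylide by lithium tert-butyl peroxide (the acetylide carbon attacks the peroxide oxygen, tert-butoxide leaves) gives the ynolate, which the bulky silyl triflate should capture on oxygen as the isolable triisopropylsilyl ynol ether.

**Step 7**
Reactants: 10 ({[4-(benzyloxy)-2,6-di(propan-2-yloxy)phenyl]ethynyl}oxy)tri(propan-2-yl)silane; 11 3-ethoxycyclobut-2-en-1-one
Product: 16 4'-(benzyloxy)-4-ethoxy-2',6'-di(propan-2-yloxy)-6-{[tri(propan-2-yl)silyl]oxy}biphenyl-2-ol, via ethoxyvinylketene 12 (not isolated), via vinylcyclobutenone 13 (not isolated), via dienylketene 14 (not isolated), via cyclohexadienone 15 (not isolated)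
Conditions: 11 (1.5 equiv, added in portions), PhMe, 110 °C, sealed tube
Reagents that add atoms: none
Why: Proposed new method: thermal 4π electrocyclic opening of 11 should give vinylketene 12, whose carbonyl carbon is attacked by the nucleophilic aryl-bearing carbon of the polarised ynol ether 10 in a [2+2] cycloaddition to racemic 13; a second 4π opening gives dienylketene 14, 6π electrocyclisation gives dienone 15, and tautomerisation gives phenol 16. The closest known reaction is the Danheiser benzannulation of cyclobutenones with siloxyalkynes to resorcinol monosilyl ethers; a 3-alkoxycyclobutenone and a di-ortho-alkoxyaryl siloxyalkyne have not been shown in it. The one ring formed, ring A of unit 2, is closed by the 6π electrocyclisation (C4a–C8a, between the ketene carbon and the terminal CH2) after the intermolecular [2+2] event has made C8–C8a and C6–C7. No stereocentre survives: the sp3 carbon of 13 is lost on ring opening, and 16 has no stereogenic axis because the old ring carries two identical ortho substituents. The step needs only regioselectivity in the [2+2] event, and the oxygen-donor polarisation of the ynol ether secures it, placing the aryl group between the free hydroxyl (later O1 on C8a) and the silyl ether (C7) with the ethoxy group para (C5). The linear alkyne holds the two ortho isopropoxy groups away from the reacting carbons, so steric load at the later axis arises only once the ring is made.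

**Step 8**
Reactants: 16 4'-(benzyloxy)-4-ethoxy-2',6'-di(propan-2-yloxy)-6-{[tri(propan-2-yl)silyl]oxy}biphenyl-2-ol
Product: 17 4-ethoxy-2',6'-di(propan-2-yloxy)-6-{[tri(propan-2-yl)silyl]oxy}biphenyl-2,4'-diol
Conditions: H2 (1 atm), Pd/C, EtOAc–EtOH, rt
Reagents that add atoms: none
Why: Hydrogenolysis of the benzyl aryl ether under neutral conditions frees the phenol para to the axis, while silyl, isopropyl and ethyl ethers are inert and nothing else is reducible.

**Step 9**
Reactants: 17 4-ethoxy-2',6'-di(propan-2-yloxy)-6-{[tri(propan-2-yl)silyl]oxy}biphenyl-2,4'-diol; 18 ethyl 3-(4-methoxyphenyl)prop-2-ynoate (2.5 equiv)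
Product: 19 diethyl (2Z,2'Z)-3,3'-{[4-ethoxy-2',6'-di(propan-2-yloxy)-6-{[tri(propan-2-yl)silyl]oxy}biphenyl-2,4'-diyl]bis(oxy)}bis[3-(4-methoxyphenyl)prop-2-enoate]
Conditions: Cs2CO3 (0.3 equiv), dry DMF, 50 °C
Reagents that add atoms: none
Why: Oxa-Michael addition of both phenoxides to the β-carbon of the aryl propiolate (the classical first stage of the flavone synthesis from phenols and arylpropiolic esters) should give the Z enoates by anti addition; a substoichiometric base in dry solvent at moderate temperature is chosen to spare the hindered aryl silyl ether.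

**Step 10**
Reactants: 19 the bis(ethyl enoate)
Product: 20 (2Z,2'Z)-3,3'-{[4-ethoxy-2',6'-di(propan-2-yloxy)-6-{[tri(propan-2-yl)silyl]oxy}biphenyl-2,4'-diyl]bis(oxy)}bis[3-(4-methoxyphenyl)prop-2-enoic acid]
Conditions: Me3SnOH, ClCH2CH2Cl, 80 °C; then cold 1 M HCl wash
Reagents that add atoms: trimethyltin hydroxide, C[Sn](C)(C)O
Why: Trimethyltin hydroxide cleaves the ethyl esters by tin-assisted delivery of hydroxide under nearly neutral conditions, sparing the aryl silyl ether and the β-aryloxy enoate that aqueous alkali would endanger.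

**Step 11**
Reactants: 20 the bis(enoic acid)
Product: 22 6-[5-ethoxy-2-(4-methoxyphenyl)-4-oxo-7-{[tri(propan-2-yl)silyl]oxy}-4H-chromen-8-yl]-2-(4-methoxyphenyl)-5,7-di(propan-2-yloxy)-4H-chromen-4-one, via bis(trifluoroacetyl) mixed anhydride 21 (not isolated)
Conditions: (CF3CO)2O, CH2Cl2, 0 °C to rt
Reagents that add atoms: trifluoroacetic anhydride, O=C(OC(=O)C(F)(F)F)C(F)(F)F (trifluoroacetyl groups of 21 only)
Why: Each mixed anhydride should acylate the adjacent 1,3,5-trioxygenated ring ortho to the vinyl ether oxygen (intramolecular Friedel–Crafts acylation, 6-membered closure, well known for aryloxy acids of activated arenes); on the old ring the two ortho sites are equivalent and give the 6-linked unit 1, on the new ring only C4a is free so the 8-linked unit 2 results, and any E enoate can equilibrate through the push–pull acyl cation.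

**Step 12**
Reactants: 22 the silyl-protected biflavone
Product: 23 6-[5-ethoxy-7-hydroxy-2-(4-methoxyphenyl)-4-oxo-4H-chromen-8-yl]-2-(4-methoxyphenyl)-5,7-di(propan-2-yloxy)-4H-chromen-4-one
Conditions: Bu4NF, THF, 0 °C; aq NH4Cl
Reagents that add atoms: none
Why: Fluoride cleaves the aryl O–Si bond (strong Si–F bond, phenoxide para to the C4 carbonyl as leaving group), and nothing else in the molecule responds to fluoride.

**Step 13**
Reactants: 23 the 7-hydroxy biflavone triether
Product: 24 5,7-dihydroxy-6-[5,7-dihydroxy-2-(4-methoxyphenyl)-4-oxo-4H-chromen-8-yl]-2-(4-methoxyphenyl)-4H-chromen-4-one (target)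
Conditions: BCl3 (excess), CH2Cl2, −78 °C to rt; MeOH, then H2O
Reagents that add atoms: none
Why: Lewis-acid ether cleavage: BCl3 should ionise the two isopropyl aryl ethers and open the ethyl ether held in a chelate with the C4 carbonyl of unit 2 (peri position), while the non-chelated anisyl methyl ethers are known to resist BCl3 at room temperature.

**Compound list**

1 | 2-iodobenzene-1,3-diol | Oc1cccc(O)c1I | starting material
2 | 2-iodo-1,3-di(propan-2-yloxy)benzene | CC(C)Oc1cccc(OC(C)C)c1I | intermediate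
3 | 2-[4-iodo-3,5-di(propan-2-yloxy)phenyl]-4,4,5,5-tetramethyl-1,3,2-dioxaborolane | CC(C)Oc1cc(B2OC(C)(C)C(C)(C)O2)cc(OC(C)C)c1I | intermediate (not isolated)
4 | 4-iodo-3,5-di(propan-2-yloxy)phenol | CC(C)Oc1cc(O)cc(OC(C)C)c1I | intermediate
5 | 5-(benzyloxy)-2-iodo-1,3-di(propan-2-yloxy)benzene | CC(C)Oc1cc(OCc2ccccc2)cc(OC(C)C)c1I | intermediate
6 | {[4-(benzyloxy)-2,6-di(propan-2-yloxy)phenyl]ethynyl}(trimethyl)silane | CC(C)Oc1cc(OCc2ccccc2)cc(OC(C)C)c1C#C[Si](C)(C)C | intermediate
7 | 5-(benzyloxy)-2-ethynyl-1,3-di(propan-2-yloxy)benzene | CC(C)Oc1cc(OCc2ccccc2)cc(OC(C)C)c1C#C | intermediate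
8 | lithium [4-(benzyloxy)-2,6-di(propan-2-yloxy)phenyl]acetylide | [Li+].[C-]#Cc1c(OC(C)C)cc(OCc2ccccc2)cc1OC(C)C | intermediate (not isolated)
9 | lithium 2-[4-(benzyloxy)-2,6-di(propan-2-yloxy)phenyl]ethyn-1-olate | [Li+].[O-]C#Cc1c(OC(C)C)cc(OCc2ccccc2)cc1OC(C)C | intermediate (not isolated)
10 | ({[4-(benzyloxy)-2,6-di(propan-2-yloxy)phenyl]ethynyl}oxy)tri(propan-2-yl)silane | CC(C)Oc1cc(OCc2ccccc2)cc(OC(C)C)c1C#CO[Si](C(C)C)(C(C)C)C(C)C | intermediate (key-step precursor)
11 | 3-ethoxycyclobut-2-en-1-one | CCOC1=CC(=O)C1 | starting material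
12 | 3-ethoxybuta-1,3-dien-1-one | CCOC(=C)C=C=O | intermediate (not isolated)
13 | 2-[4-(benzyloxy)-2,6-di(propan-2-yloxy)phenyl]-4-(1-ethoxyethenyl)-3-{[tri(propan-2-yl)silyl]oxy}cyclobut-2-en-1-one (racemic) | CCOC(=C)C1C(=O)C(c2c(OC(C)C)cc(OCc3ccccc3)cc2OC(C)C)=C1O[Si](C(C)C)(C(C)C)C(C)C | intermediate (not isolated)
14 | (3E)-2-[4-(benzyloxy)-2,6-di(propan-2-yloxy)phenyl]-5-ethoxy-3-{[tri(propan-2-yl)silyl]oxy}hexa-1,3,5-trien-1-one | O=C=C(c1c(OC(C)C)cc(OCc2ccccc2)cc1OC(C)C)/C(O[Si](C(C)C)(C(C)C)C(C)C)=C\C(=C)OCC | intermediate (not isolated)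
15 | 2-[4-(benzyloxy)-2,6-di(propan-2-yloxy)phenyl]-5-ethoxy-3-{[tri(propan-2-yl)silyl]oxy}cyclohexa-2,4-dien-1-one | O=C1CC(OCC)=CC(O[Si](C(C)C)(C(C)C)C(C)C)=C1c1c(OC(C)C)cc(OCc2ccccc2)cc1OC(C)C | intermediate (not isolated)
16 | 4'-(benzyloxy)-4-ethoxy-2',6'-di(propan-2-yloxy)-6-{[tri(propan-2-yl)silyl]oxy}biphenyl-2-ol | Oc1cc(OCC)cc(O[Si](C(C)C)(C(C)C)C(C)C)c1-c1c(OC(C)C)cc(OCc2ccccc2)cc1OC(C)C | intermediate (key-step product)
17 | 4-ethoxy-2',6'-di(propan-2-yloxy)-6-{[tri(propan-2-yl)silyl]oxy}biphenyl-2,4'-diol | CCOc1cc(O)c(c(O[Si](C(C)C)(C(C)C)C(C)C)c1)-c1c(OC(C)C)cc(O)cc1OC(C)C | intermediate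
18 | ethyl 3-(4-methoxyphenyl)prop-2-ynoate | CCOC(=O)C#Cc1ccc(OC)cc1 | starting material
19 | diethyl (2Z,2'Z)-3,3'-{[4-ethoxy-2',6'-di(propan-2-yloxy)-6-{[tri(propan-2-yl)silyl]oxy}biphenyl-2,4'-diyl]bis(oxy)}bis[3-(4-methoxyphenyl)prop-2-enoate] | CCOC(=O)/C=C(\Oc1cc(OCC)cc(O[Si](C(C)C)(C(C)C)C(C)C)c1-c1c(OC(C)C)cc(O/C(=C\C(=O)OCC)c2ccc(OC)cc2)cc1OC(C)C)c1ccc(OC)cc1 | intermediate
20 | (2Z,2'Z)-3,3'-{[4-ethoxy-2',6'-di(propan-2-yloxy)-6-{[tri(propan-2-yl)silyl]oxy}biphenyl-2,4'-diyl]bis(oxy)}bis[3-(4-methoxyphenyl)prop-2-enoic acid] | OC(=O)/C=C(\Oc1cc(OCC)cc(O[Si](C(C)C)(C(C)C)C(C)C)c1-c1c(OC(C)C)cc(O/C(=C\C(=O)O)c2ccc(OC)cc2)cc1OC(C)C)c1ccc(OC)cc1 | intermediate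
21 | bis(trifluoroacetic) mixed anhydride of diacid 20 | FC(F)(F)C(=O)OC(=O)/C=C(\Oc1cc(OCC)cc(O[Si](C(C)C)(C(C)C)C(C)C)c1-c1c(OC(C)C)cc(O/C(=C\C(=O)OC(=O)C(F)(F)F)c2ccc(OC)cc2)cc1OC(C)C)c1ccc(OC)cc1 | intermediate (not isolated)
22 | 6-[5-ethoxy-2-(4-methoxyphenyl)-4-oxo-7-{[tri(propan-2-yl)silyl]oxy}-4H-chromen-8-yl]-2-(4-methoxyphenyl)-5,7-di(propan-2-yloxy)-4H-chromen-4-one | COc1ccc(-c2cc(=O)c3c(OC(C)C)c(-c4c(O[Si](C(C)C)(C(C)C)C(C)C)cc(OCC)c5c(=O)cc(-c6ccc(OC)cc6)oc45)c(OC(C)C)cc3o2)cc1 | intermediate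
23 | 6-[5-ethoxy-7-hydroxy-2-(4-methoxyphenyl)-4-oxo-4H-chromen-8-yl]-2-(4-methoxyphenyl)-5,7-di(propan-2-yloxy)-4H-chromen-4-one | COc1ccc(-c2cc(=O)c3c(OC(C)C)c(-c4c(O)cc(OCC)c5c(=O)cc(-c6ccc(OC)cc6)oc45)c(OC(C)C)cc3o2)cc1 | intermediate
24 | 5,7-dihydroxy-6-[5,7-dihydroxy-2-(4-methoxyphenyl)-4-oxo-4H-chromen-8-yl]-2-(4-methoxyphenyl)-4H-chromen-4-one | COc1ccc(-c2cc(=O)c3c(O)c(-c4c(O)cc(O)c5c(=O)cc(-c6ccc(OC)cc6)oc45)c(O)cc3o2)cc1 | target

**Step count and risks**

Total step count: 13. Longest linear sequence: 13 steps (1 to 24); 11 and 18 are bought.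

Steps most likely to fail:

1. Step 7 (proposed new method). The alkoxy-stabilised cyclobutenone may open only at temperatures where the siloxyalkyne rearranges or the vinylketene dimerises, and the [2+2] event at the alkyne carbon bearing the di-ortho-substituted aryl group may be slow. Fallback with known chemistry, setting out from aryl iodide 5: the biaryl bond is made by a Negishi coupling of the kind used for tetra-ortho-substituted biaryls, and the two flanking oxygens are told apart afterwards. 5-Ethoxybenzene-1,3-diol is protected with MOMCl/i-Pr2NEt to give 1-ethoxy-3,5-bis(methoxymethoxy)benzene F1. n-BuLi (THF, 0 °C) lithiates F1 between the two acetal oxygens and ZnCl2 gives [4-ethoxy-2,6-bis(methoxymethoxy)phenyl]zinc chloride F2. Coupling of F2 with 5 (Pd2(dba)3, RuPhos, THF–NMP, 70 °C) gives 4'-(benzyloxy)-4-ethoxy-2,6-bis(methoxymethoxy)-2',6'-di(propan-2-yloxy)biphenyl F3. HCl in MeOH removes both acetals to give 4'-(benzyloxy)-4-ethoxy-2',6'-di(propan-2-yloxy)biphenyl-2,6-diol F4. One equivalent of i-Pr3SiOTf with 2,6-lutidine (CH2Cl2, −78 °C) silylates one of the two equivalent hydroxyls (any bis-silyl ether is returned to F4 with Bu4NF), which gives 16; the route resumes at step 8.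

2. Step 9. Conjugate addition may stall at the phenoxide flanked by the biaryl axis, and harder forcing invites attack of phenoxide or carbonate on the aryl silyl ether, which would free a third phenol. Fallback, setting out from 17: the pyranone rings are built by the chalcone route, in which loss of the silyl group is harmless. Bu4NF gives 4-ethoxy-2',6'-di(propan-2-yloxy)biphenyl-2,4',6-triol F5. AcOH/BF3·OEt2 (70 °C) acetylates each ring ortho to a hydroxyl (boron-chelate-directed; on the new ring the two candidate sites are equivalent) to give 1,1'-[4-ethoxy-2,4',6-trihydroxy-2',6'-di(propan-2-yloxy)biphenyl-3,3'-diyl]di(ethan-1-one) F6. Claisen–Schmidt condensation with 4-methoxybenzaldehyde (KOH, EtOH) gives (2E,2'E)-1,1'-[4-ethoxy-2,4',6-trihydroxy-2',6'-di(propan-2-yloxy)biphenyl-3,3'-diyl]bis[3-(4-methoxyphenyl)prop-2-en-1-one] F7. I2 (catalytic) in DMSO at 130 °C cyclises and dehydrogenates both 2'-hydroxychalcones to give 23; the route resumes at step 13.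

3. Step 10. Hydrolysis of the conjugated, electron-rich ethyl esters by the tin hydroxide may be sluggish, and prolonged heating may start to remove the silyl group, giving mixtures. Fallback, setting out from 19: the silyl ether is given up on purpose and the ring closure is run on the free phenol. Aqueous LiOH in THF–MeOH (50 °C) cleaves both esters and the aryl silyl ether to give (2Z,2'Z)-3,3'-{[4-ethoxy-6-hydroxy-2',6'-di(propan-2-yloxy)biphenyl-2,4'-diyl]bis(oxy)}bis[3-(4-methoxyphenyl)prop-2-enoic acid] F8. P2O5–MeSO3H (Eaton's reagent, rt) closes both pyranone rings by Friedel–Crafts acylation with the hydroxyl left free as para activator of C4a of unit 2, giving 23; the route resumes at step 13.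

**Further compounds**

F1 | step 7 | 1-ethoxy-3,5-bis(methoxymethoxy)benzene | CCOc1cc(OCOC)cc(OCOC)c1
F2 | step 7 | [4-ethoxy-2,6-bis(methoxymethoxy)phenyl]zinc chloride | CCOc1cc(OCOC)c([Zn]Cl)c(OCOC)c1
F3 | step 7 | 4'-(benzyloxy)-4-ethoxy-2,6-bis(methoxymethoxy)-2',6'-di(propan-2-yloxy)biphenyl | CCOc1cc(OCOC)c(c(OCOC)c1)-c1c(OC(C)C)cc(OCc2ccccc2)cc1OC(C)C
F4 | step 7 | 4'-(benzyloxy)-4-ethoxy-2',6'-di(propan-2-yloxy)biphenyl-2,6-diol | CCOc1cc(O)c(c(O)c1)-c1c(OC(C)C)cc(OCc2ccccc2)cc1OC(C)C
F5 | step 9 | 4-ethoxy-2',6'-di(propan-2-yloxy)biphenyl-2,4',6-triol | CCOc1cc(O)c(c(O)c1)-c1c(OC(C)C)cc(O)cc1OC(C)C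
F6 | step 9 | 1,1'-[4-ethoxy-2,4',6-trihydroxy-2',6'-di(propan-2-yloxy)biphenyl-3,3'-diyl]di(ethan-1-one) | CCOc1cc(O)c(c(O)c1C(C)=O)-c1c(OC(C)C)cc(O)c(C(C)=O)c1OC(C)C
F7 | step 9 | (2E,2'E)-1,1'-[4-ethoxy-2,4',6-trihydroxy-2',6'-di(propan-2-yloxy)biphenyl-3,3'-diyl]bis[3-(4-methoxyphenyl)prop-2-en-1-one] | CCOc1cc(O)c(c(O)c1C(=O)/C=C/c1ccc(OC)cc1)-c1c(OC(C)C)cc(O)c(C(=O)/C=C/c2ccc(OC)cc2)c1OC(C)C
F8 | step 10 | (2Z,2'Z)-3,3'-{[4-ethoxy-6-hydroxy-2',6'-di(propan-2-yloxy)biphenyl-2,4'-diyl]bis(oxy)}bis[3-(4-methoxyphenyl)prop-2-enoic acid] | OC(=O)/C=C(\Oc1cc(OCC)cc(O)c1-c1c(OC(C)C)cc(O/C(=C\C(=O)O)c2ccc(OC)cc2)cc1OC(C)C)c1ccc(OC)cc1
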